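Minutes of the meeting on teal and grey.

The analyst opened with the leftover: in the winter run 8.4% of the charge stood in chains at 120 min, so nearly all of the free monomer was still free 40.0 min after the feed ended.

in all of them: initiator 2.5 mol%
- dusk: free monomer 0.0084 M (fed, over 80 min); run made earlier; the fed solution adds 0.10 times the starting volume
- summer: free monomer 0.018 M (fed, over 80 min); run made earlier; the fed solution adds 0.10 times the starting volume
- winter: free monomer 0.019 M (fed, over 80 min); run made earlier; the fed solution adds 0.10 times the starting volume
- teal: free monomer 0.012 M (fed, over 80 min); the fed solution adds 0.10 times the starting volume; time 4.0 h
- grey: free monomer 0.025 M (fed, over 80 min); the fed solution adds 0.10 times the starting volume; time 4.0 h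

- dusk (time / min: monomer in chains / %): 10.0: 0.8; 20.0: 1.6; 30.0: 0; 60.0: 4.1; 120: 5.7
- summer (time / min: monomer in chains / %): 10.0: 0; 30.0: 2.3; 60.0: 6.1; 80.0: 6.0; 120: 7.8
- winter (time / min: monomer in chains / %): 10.0: 0; 30.0: 2.3; 60.0: 4.3; 80.0: 8.3; 120: 8.4

(each reading ± 1 percentage point)

- charges are per starting volume, the dose included; the dosed solution carries all of it
- the average divides the monomer in chains by the number of chains begun, living and dead together
- what was read earlier has a scatter of 1 percentage point, one standard deviation
- the earlier runs do not show the number of chains; that part of a forecast is a guess
- percentages count the whole charge, also what has not yet gone in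

- which of the two ends with the longer chains by the average number of monomer units in a chain (chains begun, living or dead) ("neither" if they lie within 10%) (teal / grey / neither)
- average number of monomer units in a chain (chains begun, living or dead) at the end, teal
- average number of monomer units in a chain (chains begun, living or dead) at the end, grey

The process lead answered that the question concerns length, not yield, and proposed counting turnovers. The proposal assumes that each initiator begins one chain, which the runs cannot show. At 2.5 mol% initiator, the charge holds 40.0 units of free monomer per initiator, the start ratio, usually called the monomer-to-initiator ratio. On that assumption, and once the initiator has begun its chains, average length is the part of the charge in chains times the start ratio.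

The analyst tried it. At 120 min, dusk counts 2.28, summer 3.12 and winter 3.36, each carrying the scatter of 1 percentage point on its reading.

My own reckoning, as minute-taker, rests on that order of scattered readings, which follows the charge. Teal's 0.012 M lies between dusk's and summer's charges, so I put teal between their counts. Grey's 0.025 M is higher than winter's 0.019 M, so I put grey above winter's count, and I expect the longer chains in grey.

The forecaster then tabled 3.2 for teal and 4.6 for grey, with grey longer, and wrote of the assumption: “The chain count is a guess”. Those numbers are for 4.0 h, mine for 120 min.

The longer chains stand in grey.

    free monomer + living end → monomer in chains + living end, rate k1*[living end]*[free monomer] (k = 1.10 L mol⁻¹ s⁻¹)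
    monomer in chains + living end → free monomer + living end, rate k2*[living end] as long as [monomer in chains] is above zero (k = 0.00410 s⁻¹)
    free monomer + initiator → living end + monomer in chains (k = 0.230 L mol⁻¹ s⁻¹)
    2 living end → dead end (k = 16.0 L mol⁻¹ s⁻¹)

Teal ends at 3.66 units per chain and grey at 4.78. At 4.00 h the initiator stands at 0% of its charge in teal and 0% in grey. Teal's 9.16% of monomer in chains, times the start ratio of 40.0, gives 3.66; grey's 12.0% gives 4.80. The neighbour flask, teal with 0.62 mol% initiator, has a start ratio of 161 and holds 5.81% of monomer in chains at 4.00 h, which counts 9.37 against its average length of 9.38.

The data are simulated for substances that don't exist; scatter was added.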